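**Plan**

1. Locants: ring A is C1 (bears the ketone carbon), C2 OMe, C3 Br, C4 Me, C5 Br, C6 OH; ring B is C1' (bears the ketone carbon), C2' CHO, C3' OH, C4' H, C5' OH, C6' prenyl.
2. Retrosynthesis: the ketone and the aldehyde are first taken back to a silyl-protected CH–O and a methyl ester, then ring B is cut at C6'–C1' and C3'–C2'.
3. Ring B itself offers this cut: oxygen on C3' and C5' with only H on C4' between them and the prenyl group on C6' is the pattern left by a 1,1,3-trioxygenated diene with a prenylated terminus, so C1' and C2' can be the two carbons of an alkynoate that already carries the ring-A carbinol carbon and the future formyl carbon.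
4. Further cuts: the carbinol–alkyne bond of the ynoate (ring-A aldehyde plus methyl propiolate) and the C4–C5 bond of the diene (acetoacetate dianion plus prenyl bromide).
5. Forward: the diene is made (steps 1–3), ring A is bought, dressed and joined to the three-carbon ester chain (steps 4–8), ring B arises in step 9, and redox and protecting-group adjustment follows (steps 10–14).
6. Stereochemistry: the target has no stereocentre; the only one on the way, the carbinol carbon, is made racemic and is erased when it becomes the ketone.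

Key step: step 9

Remark (assumption): the target SMILES has no stereodescriptor and the molecule has no stereocentre, so "single enantiomer" is read as the achiral compound as drawn. Abbreviation used in names below: Ar = 3,5-dibromo-2-methoxy-6-(methoxymethoxy)-4-methylphenyl.

**Route**

Step 1
Reactants: 1 methyl acetoacetate; 2 1-bromo-3-methylbut-2-ene (prenyl bromide)
Product: 4 methyl 7-methyl-3-oxooct-6-enoate, via acetoacetate dianion 3 (not isolated)
Conditions: NaH, THF, 0 °C; n-BuLi, 0 °C; then 2, 0 °C → rt; aq. HCl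
Reagents that add atoms: none
Why: γ-alkylation of a β-keto ester dianion, in which the terminal carbanion is the more reactive site and should attack the primary allylic bromide by SN2 to place the prenyl group on C4.

Step 2
Reactants: 4 methyl 7-methyl-3-oxooct-6-enoate
Product: 5 methyl 7-methyl-3-(trimethylsilyloxy)octa-2,6-dienoate (2E/2Z mixture, geometry irrelevant)
Conditions: TMSCl, Et3N, hexane, rt; filter, concentrate
Reagents that add atoms: chlorotrimethylsilane, C[Si](C)(C)Cl
Why: O-silylation of the enol of a β-keto ester (silyl enol ether formation) should give the conjugated silyloxy enoate, whose C2=C3 geometry is lost in the next step.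

Step 3
Reactants: 5 methyl 7-methyl-3-(trimethylsilyloxy)octa-2,6-dienoate
Product: 7 (3Z)-1-methoxy-7-methyl-1,3-bis(trimethylsilyloxy)octa-1,3,6-triene, via lithium dienolate 6 (not isolated)
Conditions: LDA, THF, −78 °C; TMSCl, −78 °C → rt; hexane, filter, concentrate (used crude)
Reagents that add atoms: chlorotrimethylsilane, C[Si](C)(C)Cl
Why: γ-deprotonation of the silyloxy enoate gives an extended ester dienolate that is silylated on oxygen (standard preparation of 1-alkoxy-1,3-bis(silyloxy)dienes), and the new C3=C4 bond should form mainly with the prenyl CH2 pointing outward (3Z), the geometry that can reach the s-cis conformation.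

Step 4
Reactants: 8 2,6-dimethoxy-4-methylbenzaldehyde
Product: 9 2-hydroxy-6-methoxy-4-methylbenzaldehyde
Conditions: BCl3 (1.2 equiv), CH2Cl2, −78 → 0 °C; H2O
Reagents that add atoms: none
Why: chelation-controlled ortho-demethylation, in which boron bound to the aldehyde oxygen cleaves one flanking methyl ether and the resulting aryloxyboron chelate should protect the second.

Step 5
Reactants: 9 2-hydroxy-6-methoxy-4-methylbenzaldehyde
Product: 10 3,5-dibromo-2-hydroxy-6-methoxy-4-methylbenzaldehyde
Conditions: NBS (2.2 equiv), MeCN, 0 °C → rt, dark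
Reagents that add atoms: N-bromosuccinimide, O=C1CCC(=O)N1Br
Why: electrophilic aromatic bromination, for which the only two free ring positions (C3 ortho to OH, C5 para to OH and ortho to OMe) are both activated, so exhaustive bromination should give a single product.

Step 6
Reactants: 10 3,5-dibromo-2-hydroxy-6-methoxy-4-methylbenzaldehyde
Product: 11 3,5-dibromo-2-methoxy-6-(methoxymethoxy)-4-methylbenzaldehyde (ArCHO)
Conditions: MOMCl, iPr2NEt, CH2Cl2, 0 °C → rt
Reagents that add atoms: chloromethyl methyl ether, COCCl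
Why: O-alkylation of an acidic phenol (Williamson-type acetal formation) masks it against the acetylide, hydride, fluoride and oxidant used later.

Step 7
Reactants: 11 3,5-dibromo-2-methoxy-6-(methoxymethoxy)-4-methylbenzaldehyde; 12 methyl propiolate
Product: 14 methyl 4-Ar-4-hydroxybut-2-ynoate (racemic), via methyl 3-lithiopropiolate 13 (not isolated)
Conditions: 12, LiHMDS, THF, −78 °C; then 11, −78 °C; AcOH quench at −78 °C
Reagents that add atoms: none
Why: 1,2-addition of a lithium acetylide to an aldehyde, with no alkyllithium present so the aryl bromides stay intact; the new carbinol centre is formed racemic on purpose because it is oxidised later.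

Step 8
Reactants: 14 methyl 4-Ar-4-hydroxybut-2-ynoate (racemic)
Product: 15 methyl 4-[tert-butyl(dimethyl)silyl]oxy-4-[3,5-dibromo-2-methoxy-6-(methoxymethoxy)-4-methylphenyl]but-2-ynoate (racemic)
Conditions: TBSOTf (1.2 equiv), 2,6-lutidine, CH2Cl2, −78 → 0 °C
Reagents that add atoms: tert-butyldimethylsilyl triflate, CC(C)(C)[Si](C)(C)OS(=O)(=O)C(F)(F)F
Why: silylation of a hindered secondary alcohol with a silyl triflate, run cold with a hindered base so that the aryl MOM ether survives and the base-sensitive 4-oxy-ynoate does not isomerise.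

Step 9
Reactants: 15 methyl 4-[tert-butyl(dimethyl)silyl]oxy-4-[3,5-dibromo-2-methoxy-6-(methoxymethoxy)-4-methylphenyl]but-2-ynoate (racemic); 7 (3Z)-1-methoxy-7-methyl-1,3-bis(trimethylsilyloxy)octa-1,3,6-triene
Product: 18 methyl 2-{[tert-butyl(dimethyl)silyl]oxy[3,5-dibromo-2-methoxy-6-(methoxymethoxy)-4-methylphenyl]methyl}-4,6-dihydroxy-3-(3-methylbut-2-enyl)benzoate (racemic), via cyclohexa-1,4-diene cycloadduct 16 (not isolated), via bis(trimethylsilyl) aryl ether 17 (not isolated)
Conditions: 7 (3 equiv), PhMe (ca. 1 M), 110 °C, sealed tube; then 1 M HCl (aq)/THF, 0 °C, short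
Reagents that add atoms: none
Why: A thermal, asynchronous normal-demand [4+2] cycloaddition is expected, in which the most nucleophilic diene carbon (C4 of 7, the prenyl-bearing future C6') bonds to the β-carbon of the ynoate (future C1') while the ketene-acetal carbon C1 (future C3') closes on the α-carbon (future C2') to give cyclohexa-1,4-diene 16. 1,4-Elimination of methanol (OMe on C3' with H on C6') should aromatise 16 to 17, and the dilute-acid work-up hydrolyses both aryl TMS ethers to 18 while the MOM and TBS ethers remain. The closest known reaction type is the Diels–Alder benzannulation of 1-alkoxy-1,3-bis(silyloxy)-1,3-dienes with alkynoates to give resorcylates. Ring B closes in an intermolecular [4+2] mode that forms C6'–C1' and C3'–C2'. No lasting stereocentre is made, since those of 16 vanish on aromatisation and the racemic carbinol carbon is carried through unchanged. Regioselectivity is the one selectivity needed, and it is secured by the ester being the only acceptor on the alkyne (the ring-A carbon is deliberately held at the silyl-ether level), while an excess of diene compensates for the congestion at both bond-forming carbons.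

Step 10
Reactants: 18 methyl 2-{[TBSO](Ar)methyl}-4,6-dihydroxy-3-(3-methylbut-2-enyl)benzoate (racemic)
Product: 19 methyl 2-{[TBSO](Ar)methyl}-4,6-bis(methoxymethoxy)-3-(3-methylbut-2-enyl)benzoate (racemic)
Conditions: NaH, MOMCl, DMF, 0 °C → rt
Reagents that add atoms: chloromethyl methyl ether, COCCl
Why: O-alkylation of both phenoxides, including the hydrogen-bonded one next to the ester, leaves no free phenol for hydride, fluoride or activated DMSO and puts the same group on all three phenols.

Step 11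
Reactants: 19 methyl 2-{[TBSO](Ar)methyl}-4,6-bis(methoxymethoxy)-3-(3-methylbut-2-enyl)benzoate (racemic)
Product: 20 [2-{[TBSO](Ar)methyl}-4,6-bis(methoxymethoxy)-3-(3-methylbut-2-enyl)phenyl]methanol (racemic)
Conditions: DIBAL-H (4 equiv), CH2Cl2, −78 → 0 °C; Rochelle salt
Reagents that add atoms: none
Why: hydride reduction of an aryl ester to the benzylic alcohol, done before desilylation because a free carbinol ortho to the ester would lactonise to a phthalide.

Step 12
Reactants: 20 [2-{[TBSO](Ar)methyl}-4,6-bis(methoxymethoxy)-3-(3-methylbut-2-enyl)phenyl]methanol (racemic)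
Product: 21 Ar[2-(hydroxymethyl)-3,5-bis(methoxymethoxy)-6-(3-methylbut-2-enyl)phenyl]methanol (racemic diol)
Conditions: TBAF, THF, 0 °C → rt; Et3N-deactivated SiO2
Reagents that add atoms: none
Why: fluoride cleavage of a silyl ether, to which MOM ethers, aryl bromides and the prenyl group are inert; acid is avoided so the electron-rich diaryl carbinol cannot ionise or close to a phthalan.

Step 13
Reactants: 21 Ar[2-(hydroxymethyl)-3,5-bis(methoxymethoxy)-6-(3-methylbut-2-enyl)phenyl]methanol (racemic diol)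
Product: 23 2-[3,5-dibromo-2-methoxy-6-(methoxymethoxy)-4-methylbenzoyl]-4,6-bis(methoxymethoxy)-3-(3-methylbut-2-enyl)benzaldehyde, via bis(alkoxysulfonium) dichloride 22 (not isolated)
Conditions: (COCl)2 (5 equiv), DMSO (10 equiv), CH2Cl2, −78 °C; 21, −78 → −45 °C; Et3N, → 0 °C
Reagents that add atoms: none
Why: Swern oxidation, in which both hydroxyls are turned into alkoxysulfonium ions before any base is added, so the primary and the secondary carbinol are oxidised in one operation and no hydroxy-aldehyde is left to close to a lactol and over-oxidise to a phthalide.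

Step 14
Reactants: 23 2-[3,5-dibromo-2-methoxy-6-(methoxymethoxy)-4-methylbenzoyl]-4,6-bis(methoxymethoxy)-3-(3-methylbut-2-enyl)benzaldehyde
Product: 24 Pestalone D, 2-(3,5-dibromo-2-hydroxy-6-methoxy-4-methylbenzoyl)-4,6-dihydroxy-3-(3-methylbut-2-enyl)benzaldehyde
Conditions: 6 M HCl (aq)/THF (1:4), rt
Reagents that add atoms: none
Why: acid hydrolysis of three aryl MOM acetals, two of which sit ortho to a carbonyl and leave readily; aqueous THF in place of an alcohol avoids acetalisation of the o-acylbenzaldehyde, and room temperature limits addition of the C5' phenol to the prenyl double bond.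

**Compound list**

1 | methyl acetoacetate | COC(=O)CC(C)=O | starting material
2 | 1-bromo-3-methylbut-2-ene (prenyl bromide) | CC(C)=CCBr | starting material
3 | methyl acetoacetate dianion (sodium lithium salt) | [Na+].[Li+].COC(=O)C=C([O-])[CH2-] | intermediate (not isolated)
4 | methyl 7-methyl-3-oxooct-6-enoate | COC(=O)CC(=O)CCC=C(C)C | intermediate
5 | methyl 7-methyl-3-(trimethylsilyloxy)octa-2,6-dienoate (2E/2Z mixture) | COC(=O)C=C(O[Si](C)(C)C)CCC=C(C)C | intermediate
6 | lithium (3Z)-1-methoxy-7-methyl-3-(trimethylsilyloxy)octa-1,3,6-trien-1-olate | [Li+].COC([O-])=C/C(O[Si](C)(C)C)=C/CC=C(C)C | intermediate (not isolated)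
7 | (3Z)-1-methoxy-7-methyl-1,3-bis(trimethylsilyloxy)octa-1,3,6-triene (C1=C2 geometry not defined) | COC(O[Si](C)(C)C)=C/C(O[Si](C)(C)C)=C/CC=C(C)C | intermediate
8 | 2,6-dimethoxy-4-methylbenzaldehyde | COc1cc(C)cc(OC)c1C=O | starting material
9 | 2-hydroxy-6-methoxy-4-methylbenzaldehyde | COc1cc(C)cc(O)c1C=O | intermediate
10 | 3,5-dibromo-2-hydroxy-6-methoxy-4-methylbenzaldehyde | COc1c(Br)c(C)c(Br)c(O)c1C=O | intermediate
11 | 3,5-dibromo-2-methoxy-6-(methoxymethoxy)-4-methylbenzaldehyde | COc1c(Br)c(C)c(Br)c(OCOC)c1C=O | intermediate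
12 | methyl propiolate (methyl prop-2-ynoate) | COC(=O)C#C | starting material
13 | methyl 3-lithioprop-2-ynoate | COC(=O)C#C[Li] | intermediate (not isolated)
14 | methyl 4-[3,5-dibromo-2-methoxy-6-(methoxymethoxy)-4-methylphenyl]-4-hydroxybut-2-ynoate (racemic) | COc1c(Br)c(C)c(Br)c(OCOC)c1C(O)C#CC(=O)OC | intermediate
15 | methyl 4-[tert-butyl(dimethyl)silyl]oxy-4-[3,5-dibromo-2-methoxy-6-(methoxymethoxy)-4-methylphenyl]but-2-ynoate (racemic) | COc1c(Br)c(C)c(Br)c(OCOC)c1C(O[Si](C)(C)C(C)(C)C)C#CC(=O)OC | intermediate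
16 | methyl 2-{[tert-butyl(dimethyl)silyl]oxy[3,5-dibromo-2-methoxy-6-(methoxymethoxy)-4-methylphenyl]methyl}-6-methoxy-3-(3-methylbut-2-enyl)-4,6-bis(trimethylsilyloxy)cyclohexa-1,4-diene-1-carboxylate (diastereomer mixture) | COC(=O)C1=C(C(O[Si](C)(C)C(C)(C)C)c2c(OC)c(Br)c(C)c(Br)c2OCOC)C(CC=C(C)C)C(O[Si](C)(C)C)=CC1(OC)O[Si](C)(C)C | intermediate (not isolated)
17 | methyl 2-{[tert-butyl(dimethyl)silyl]oxy[3,5-dibromo-2-methoxy-6-(methoxymethoxy)-4-methylphenyl]methyl}-3-(3-methylbut-2-enyl)-4,6-bis(trimethylsilyloxy)benzoate (racemic) | COC(=O)c1c(O[Si](C)(C)C)cc(O[Si](C)(C)C)c(CC=C(C)C)c1C(O[Si](C)(C)C(C)(C)C)c1c(OC)c(Br)c(C)c(Br)c1OCOC | intermediate (not isolated)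
18 | methyl 2-{[tert-butyl(dimethyl)silyl]oxy[3,5-dibromo-2-methoxy-6-(methoxymethoxy)-4-methylphenyl]methyl}-4,6-dihydroxy-3-(3-methylbut-2-enyl)benzoate (racemic) | COc1c(Br)c(C)c(Br)c(OCOC)c1C(O[Si](C)(C)C(C)(C)C)c1c(C(=O)OC)c(O)cc(O)c1CC=C(C)C | intermediate
19 | methyl 2-{[tert-butyl(dimethyl)silyl]oxy[3,5-dibromo-2-methoxy-6-(methoxymethoxy)-4-methylphenyl]methyl}-4,6-bis(methoxymethoxy)-3-(3-methylbut-2-enyl)benzoate (racemic) | COc1c(Br)c(C)c(Br)c(OCOC)c1C(O[Si](C)(C)C(C)(C)C)c1c(C(=O)OC)c(OCOC)cc(OCOC)c1CC=C(C)C | intermediate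
20 | [2-{[tert-butyl(dimethyl)silyl]oxy[3,5-dibromo-2-methoxy-6-(methoxymethoxy)-4-methylphenyl]methyl}-4,6-bis(methoxymethoxy)-3-(3-methylbut-2-enyl)phenyl]methanol (racemic) | COc1c(Br)c(C)c(Br)c(OCOC)c1C(O[Si](C)(C)C(C)(C)C)c1c(CO)c(OCOC)cc(OCOC)c1CC=C(C)C | intermediate
21 | [3,5-dibromo-2-methoxy-6-(methoxymethoxy)-4-methylphenyl][2-(hydroxymethyl)-3,5-bis(methoxymethoxy)-6-(3-methylbut-2-enyl)phenyl]methanol (racemic) | COc1c(Br)c(C)c(Br)c(OCOC)c1C(O)c1c(CO)c(OCOC)cc(OCOC)c1CC=C(C)C | intermediate
22 | bis(dimethylsulfonio) ether dichloride of diol 21 (both hydroxyls as O–S+Me2) | COc1c(Br)c(C)c(Br)c(OCOC)c1C(O[S+](C)C)c1c(CO[S+](C)C)c(OCOC)cc(OCOC)c1CC=C(C)C.[Cl-].[Cl-] | intermediate (not isolated)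
23 | 2-[3,5-dibromo-2-methoxy-6-(methoxymethoxy)-4-methylbenzoyl]-4,6-bis(methoxymethoxy)-3-(3-methylbut-2-enyl)benzaldehyde | COc1c(Br)c(C)c(Br)c(OCOC)c1C(=O)c1c(C=O)c(OCOC)cc(OCOC)c1CC=C(C)C | intermediate
24 | Pestalone D, 2-(3,5-dibromo-2-hydroxy-6-methoxy-4-methylbenzoyl)-4,6-dihydroxy-3-(3-methylbut-2-enyl)benzaldehyde | COc1c(Br)c(C)c(Br)c(O)c1C(=O)c1c(C=O)c(O)cc(O)c1CC=C(C)C | target

**Count and risks**

Total step count: 14. Longest linear sequence: 11 steps (steps 4–14, from 8 to 24); the diene branch (steps 1–3) joins at step 9.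

Most likely to fail:

Step 9. The cycloaddition may stall because both bond-forming carbons are congested (a prenylated diene terminus against an alkyne carbon carrying the silyloxy(aryl)methyl group), so that thermal decay of the diene outruns ring formation. The fallback sets out from 15 and swaps the ester for a stronger activating group with the same polarisation. DIBAL-H at −78 °C should reduce the ynoate to 4-[tert-butyl(dimethyl)silyl]oxy-4-Ar-but-2-yn-1-ol F1, and MnO2 should oxidise this to 4-[tert-butyl(dimethyl)silyl]oxy-4-Ar-but-2-ynal F2. This much more electrophilic ynal should combine with 7 well below 110 °C and, after the same acidic work-up, give 2-{[TBSO](Ar)methyl}-4,6-dihydroxy-3-(3-methylbut-2-enyl)benzaldehyde F3. NaH/MOMCl then gives 2-{[TBSO](Ar)methyl}-4,6-bis(methoxymethoxy)-3-(3-methylbut-2-enyl)benzaldehyde F4, and NaBH4 in MeOH reduces it to 20, where the route is rejoined.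

Step 13. The very hindered secondary hydroxyl may be activated too slowly, so that the primary alcohol is oxidised first, the hydroxy-aldehyde closes to a lactol and this is oxidised on to a phthalide. The fallback sets out from 21 and separates the two oxidations. TESCl/imidazole at 0 °C should silylate only the primary hydroxyl to give Ar[3,5-bis(methoxymethoxy)-6-(3-methylbut-2-enyl)-2-(triethylsilyloxymethyl)phenyl]methanol F5. Buffered Dess–Martin periodinane oxidises the carbinol to Ar[3,5-bis(methoxymethoxy)-6-(3-methylbut-2-enyl)-2-(triethylsilyloxymethyl)phenyl]methanone F6. HF·pyridine in THF/pyridine frees Ar[2-(hydroxymethyl)-3,5-bis(methoxymethoxy)-6-(3-methylbut-2-enyl)phenyl]methanone F7, and MnO2 oxidises its benzylic alcohol to 23. With the ketone in place first, no oxidisable lactol can form.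

Step 14. Under the acid needed for the unactivated C5' MOM ether, the freed phenol may add to the neighbouring prenyl double bond (chroman formation), or the o-acylbenzaldehyde may isomerise. The fallback sets out from 18 and masks the ring-B phenols with a group that is removed without acid. Allyl bromide/K2CO3 in DMF gives methyl 2-{[TBSO](Ar)methyl}-3-(3-methylbut-2-enyl)-4,6-bis(prop-2-enyloxy)benzoate F8. DIBAL-H gives [2-{[TBSO](Ar)methyl}-3-(3-methylbut-2-enyl)-4,6-bis(prop-2-enyloxy)phenyl]methanol F9, and TBAF gives Ar[2-(hydroxymethyl)-6-(3-methylbut-2-enyl)-3,5-bis(prop-2-enyloxy)phenyl]methanol F10. Swern oxidation as in step 13 gives 2-[3,5-dibromo-2-methoxy-6-(methoxymethoxy)-4-methylbenzoyl]-3-(3-methylbut-2-enyl)-4,6-bis(prop-2-enyloxy)benzaldehyde F11. Brief 1 M HCl/THF removes only the carbonyl-activated ring-A MOM ether, with no free phenol beside the prenyl group, to give 2-(3,5-dibromo-2-hydroxy-6-methoxy-4-methylbenzoyl)-3-(3-methylbut-2-enyl)-4,6-bis(prop-2-enyloxy)benzaldehyde F12. Pd(PPh3)4/PhSiH3 in CH2Cl2 at rt then removes both allyl groups under neutral conditions to give 24.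

**Further compounds**

F1 | step 9 | 4-[tert-butyl(dimethyl)silyl]oxy-4-[3,5-dibromo-2-methoxy-6-(methoxymethoxy)-4-methylphenyl]but-2-yn-1-ol (racemic) | COc1c(Br)c(C)c(Br)c(OCOC)c1C(O[Si](C)(C)C(C)(C)C)C#CCO
F2 | step 9 | 4-[tert-butyl(dimethyl)silyl]oxy-4-[3,5-dibromo-2-methoxy-6-(methoxymethoxy)-4-methylphenyl]but-2-ynal (racemic) | COc1c(Br)c(C)c(Br)c(OCOC)c1C(O[Si](C)(C)C(C)(C)C)C#CC=O
F3 | step 9 | 2-{[tert-butyl(dimethyl)silyl]oxy[3,5-dibromo-2-methoxy-6-(methoxymethoxy)-4-methylphenyl]methyl}-4,6-dihydroxy-3-(3-methylbut-2-enyl)benzaldehyde (racemic) | COc1c(Br)c(C)c(Br)c(OCOC)c1C(O[Si](C)(C)C(C)(C)C)c1c(C=O)c(O)cc(O)c1CC=C(C)C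
F4 | step 9 | 2-{[tert-butyl(dimethyl)silyl]oxy[3,5-dibromo-2-methoxy-6-(methoxymethoxy)-4-methylphenyl]methyl}-4,6-bis(methoxymethoxy)-3-(3-methylbut-2-enyl)benzaldehyde (racemic) | COc1c(Br)c(C)c(Br)c(OCOC)c1C(O[Si](C)(C)C(C)(C)C)c1c(C=O)c(OCOC)cc(OCOC)c1CC=C(C)C
F5 | step 13 | [3,5-dibromo-2-methoxy-6-(methoxymethoxy)-4-methylphenyl][3,5-bis(methoxymethoxy)-6-(3-methylbut-2-enyl)-2-(triethylsilyloxymethyl)phenyl]methanol (racemic) | COc1c(Br)c(C)c(Br)c(OCOC)c1C(O)c1c(CO[Si](CC)(CC)CC)c(OCOC)cc(OCOC)c1CC=C(C)C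
F6 | step 13 | [3,5-dibromo-2-methoxy-6-(methoxymethoxy)-4-methylphenyl][3,5-bis(methoxymethoxy)-6-(3-methylbut-2-enyl)-2-(triethylsilyloxymethyl)phenyl]methanone | COc1c(Br)c(C)c(Br)c(OCOC)c1C(=O)c1c(CO[Si](CC)(CC)CC)c(OCOC)cc(OCOC)c1CC=C(C)C
F7 | step 13 | [3,5-dibromo-2-methoxy-6-(methoxymethoxy)-4-methylphenyl][2-(hydroxymethyl)-3,5-bis(methoxymethoxy)-6-(3-methylbut-2-enyl)phenyl]methanone | COc1c(Br)c(C)c(Br)c(OCOC)c1C(=O)c1c(CO)c(OCOC)cc(OCOC)c1CC=C(C)C
F8 | step 14 | methyl 2-{[tert-butyl(dimethyl)silyl]oxy[3,5-dibromo-2-methoxy-6-(methoxymethoxy)-4-methylphenyl]methyl}-3-(3-methylbut-2-enyl)-4,6-bis(prop-2-enyloxy)benzoate (racemic) | COc1c(Br)c(C)c(Br)c(OCOC)c1C(O[Si](C)(C)C(C)(C)C)c1c(C(=O)OC)c(OCC=C)cc(OCC=C)c1CC=C(C)C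
F9 | step 14 | [2-{[tert-butyl(dimethyl)silyl]oxy[3,5-dibromo-2-methoxy-6-(methoxymethoxy)-4-methylphenyl]methyl}-3-(3-methylbut-2-enyl)-4,6-bis(prop-2-enyloxy)phenyl]methanol (racemic) | COc1c(Br)c(C)c(Br)c(OCOC)c1C(O[Si](C)(C)C(C)(C)C)c1c(CO)c(OCC=C)cc(OCC=C)c1CC=C(C)C
F10 | step 14 | [3,5-dibromo-2-methoxy-6-(methoxymethoxy)-4-methylphenyl][2-(hydroxymethyl)-6-(3-methylbut-2-enyl)-3,5-bis(prop-2-enyloxy)phenyl]methanol (racemic) | COc1c(Br)c(C)c(Br)c(OCOC)c1C(O)c1c(CO)c(OCC=C)cc(OCC=C)c1CC=C(C)C
F11 | step 14 | 2-[3,5-dibromo-2-methoxy-6-(methoxymethoxy)-4-methylbenzoyl]-3-(3-methylbut-2-enyl)-4,6-bis(prop-2-enyloxy)benzaldehyde | COc1c(Br)c(C)c(Br)c(OCOC)c1C(=O)c1c(C=O)c(OCC=C)cc(OCC=C)c1CC=C(C)C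
F12 | step 14 | 2-(3,5-dibromo-2-hydroxy-6-methoxy-4-methylbenzoyl)-3-(3-methylbut-2-enyl)-4,6-bis(prop-2-enyloxy)benzaldehyde | COc1c(Br)c(C)c(Br)c(O)c1C(=O)c1c(C=O)c(OCC=C)cc(OCC=C)c1CC=C(C)C
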